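**Retrosynthetic overview**

- Gericudranin D is reached by global hydrogenolysis of a precursor in which every phenol is masked as a benzyl or 4-(benzyloxy)benzyl ether.
- Ring C of that precursor is closed last, at C2–C3, by a visible-light Norrish–Yang photocyclization of an achiral arylglyoxal. The C3 carbinol, the C4 ketone and both stereocentres come from this one isomerization.
- Enabling feature: C2 is a CH that is benzylic to ring B and bonded to O1 of ring A. As the O–CH2 group of a 4-(benzyloxy)benzyl ether ortho to the C4/C3 1,2-dicarbonyl, it offers a weak C–H bond 1,7 to the aldehyde oxygen. The two ortho ether groups on ring A are symmetry-equivalent, so either gives the same product.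
- The glyoxal comes from the acetyl group (Claisen trifluoroacetylation, diazo transfer, dioxirane oxidation).
- Ring A is bought as phloroacetophenone and ring B inside the benzylating agents. Five identical 4-(benzyloxy)benzyl groups are put on ring A: two on carbon (Friedel–Crafts), then three on oxygen (Mitsunobu for two phenols, Williamson for the chelated one). Ring C is formed last.

Key step: step 7

Remark on the chemistry: in step 7 whichever enantiomer of the phosphoric acid delivers the drawn product is used.

**Step 1**
Reactants: 1 (2,4,6-trihydroxyacetophenone); 2 (4-(benzyloxy)benzyl alcohol, 2.1 equiv)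
Product: 3 triphenol ketone 3,5-bis[4-(benzyloxy)benzyl]-2,4,6-trihydroxyacetophenone
Conditions: TsOH·H2O (10 mol%), MeCN, 50 °C, slow addition of 2
Reagents that add atoms: none
Why: Two-fold Friedel–Crafts benzylation, in which the acid ionizes the p-alkoxybenzyl alcohol to a stabilized cation that attacks the only two free, strongly activated positions of ring A, while any O-benzyl ether formed reverts under the acid so that C-alkylation is the thermodynamic outcome.

**Step 2**
Reactants: 3 (triphenol ketone); 2 (4-(benzyloxy)benzyl alcohol, 2.1 equiv)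
Product: 4 diether phenol 1-{3,5-bis[4-(benzyloxy)benzyl]-2,4-bis{[4-(benzyloxy)benzyl]oxy}-6-hydroxyphenyl}ethan-1-one
Conditions: PPh3 (2.4 equiv), DIAD (diisopropyl azodicarboxylate, 2.4 equiv), THF, 0 to 23 °C
Reagents that add atoms: none
Why: Two-fold Mitsunobu etherification, in which the alkoxyphosphonium ion of 2 is displaced by the two more acidic phenols (the one para to the acetyl group, then one of the two equivalent ortho phenols), while the last ortho hydroxyl, then the only hydrogen-bond donor to the carbonyl, is strongly chelated and should stay free, and the ambident phloroglucinolate that invites C-alkylation is never generated.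

**Step 3**
Reactants: 4 (diether phenol); 5 (4-(benzyloxy)benzyl chloride, 1.5 equiv)
Product: 6 methyl ketone 3,5-bis[4-(benzyloxy)benzyl]-2,4,6-tris{[4-(benzyloxy)benzyl]oxy}acetophenone
Conditions: K2CO3 (3 equiv), DMF, 70 °C
Reagents that add atoms: none
Why: Williamson ether synthesis, in which the carbonate in a dipolar aprotic solvent breaks the chelate and the resulting mono-phenoxide of a dialkoxyarene should alkylate on oxygen, which completes the three identical ethers that serve as protecting groups on the later O5 and O7 and as the future C2/ring B unit on the ortho oxygen.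

**Step 4**
Reactants: 6 (methyl ketone)
Product: 7 trifluoromethyl 1,3-diketone 1-{3,5-bis[4-(benzyloxy)benzyl]-2,4,6-tris{[4-(benzyloxy)benzyl]oxy}phenyl}-4,4,4-trifluorobutane-1,3-dione
Conditions: LiN(SiMe3)2 (1.2 equiv), THF, −78 °C; CF3CO2CH2CF3 (1.3 equiv), −78 °C; 1 M HCl quench, 0 °C; crude product used directly
Reagents that add atoms: 2,2,2-trifluoroethyl trifluoroacetate, FC(F)(F)COC(=O)C(F)(F)F
Why: Crossed Claisen condensation of the lithium enolate of the only enolizable position with an activated trifluoroacetate gives the 1,3-diketone that activates the methyl carbon for diazo transfer.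

**Step 5**
Reactants: 7 (trifluoromethyl 1,3-diketone)
Product: 8 diazoketone 2-diazo-1-{3,5-bis[4-(benzyloxy)benzyl]-2,4,6-tris{[4-(benzyloxy)benzyl]oxy}phenyl}ethan-1-one
Conditions: 4-acetamidobenzenesulfonyl azide (1.5 equiv), Et3N (1.5 equiv), H2O (1 equiv), MeCN, 23 °C
Reagents that add atoms: 4-acetamidobenzenesulfonyl azide, CC(=O)Nc1ccc(cc1)S(=O)(=O)N=[N+]=[N-]
Why: Regitz deacylative diazo transfer, in which the sulfonyl azide delivers N2 to the activated methylene and the trifluoroacetyl group is cleaved onto the sulfonamide nitrogen, leaves the diazomethyl ketone.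

**Step 6**
Reactants: 8 (diazoketone)
Product: 9 arylglyoxal 2-{3,5-bis[4-(benzyloxy)benzyl]-2,4,6-tris{[4-(benzyloxy)benzyl]oxy}phenyl}-2-oxoacetaldehyde
Conditions: dimethyldioxirane (1.1 equiv, in acetone), CH2Cl2, 4 Å molecular sieves, 0 °C; evaporate and use at once
Reagents that add atoms: dimethyldioxirane, CC1(C)OO1
Why: Oxygen-atom transfer from the dioxirane to the nucleophilic diazo carbon with loss of N2 (the known oxidation of α-diazo ketones to glyoxals) should give the anhydrous keto aldehyde under neutral conditions, the diazo carbon reacting far faster than the alkoxyarenes.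

**Step 7**
Reactants: 9 (arylglyoxal)
Product: 11 protected dihydroflavonol (2R,3R)-2-[4-(benzyloxy)phenyl]-6,8-bis[4-(benzyloxy)benzyl]-5,7-bis{[4-(benzyloxy)benzyl]oxy}-3-hydroxychroman-4-one, via 1,6-biradical 10 (not isolated)
Conditions: hν (427 nm LED), TRIP (3,3'-bis(2,4,6-triisopropylphenyl)-1,1'-binaphthyl-2,2'-diyl hydrogen phosphate, 1.0 equiv, recovered; the enantiomer that furnishes (2R,3R)-11), 4 Å molecular sieves, degassed toluene (0.01 M), −40 °C
Reagents that add atoms: none
Why: Proposed new method: 427 nm light should excite only the n,π* band of the 1,2-dicarbonyl of 9 (the alkoxyarenes and the chromanone product are transparent there), and the triplet should abstract, through its exposed aldehyde oxygen and an eight-membered transition state (1,7-hydrogen transfer), a hydrogen from one of the two symmetry-equivalent ortho O–CH2–aryl groups to give the 1,6-biradical 10, which after intersystem crossing combines C3 with C2. The closest known reaction types are the Norrish–Yang photocyclization of 1,2-diketones (abstraction by the remote oxygen, giving 2-hydroxycyclobutanones and, from o-alkylphenyl diones, 2-hydroxyindan-1-ones) and of o-benzyloxyphenyl ketones (dihydrobenzofuran-3-ols); the six-membered closure onto an aldehyde-derived carbon and its control by a chiral acid are the untested extensions. Ring C closes by radical–radical recombination of the 1,6-biradical, a six-membered closure in which the C3–C4 hydroxy-enoxyl unit ends up inside the new ring. C3 should be set by the chiral phosphoric acid, expected to hold the nascent hydroxy-enoxyl radical by two hydrogen bonds (P–OH to O=C4 and C3–OH to O=P, the binding mode known from phosphoric-acid-controlled radical couplings of ketyl radicals derived from 1,2-dicarbonyls) and so to leave one face of C3 open, and C2 should be set relative to C3 in a half-chair closure that keeps the 4-(benzyloxy)phenyl group pseudo-equatorial and anti to the C3 hydroxyl (2,3-trans). The step needs site selectivity among ten benzylic CH2 groups (secured by reach, since only the ortho ether CH2 groups can meet a dicarbonyl oxygen), 1,7-abstraction by the aldehyde oxygen rather than 1,6-abstraction by the ketone oxygen (favoured by the doubly ortho-flanked, twisted C4 carbonyl against the unhindered aldehyde oxygen) and a high share of acid-bound substrate (full equivalent of acid, non-polar solvent, low temperature).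

**Step 8**
Reactants: 11 (protected dihydroflavonol)
Product: 12 gericudranin D (2R,3R)-3,5,7-trihydroxy-6,8-bis(4-hydroxybenzyl)-2-(4-hydroxyphenyl)chroman-4-one
Conditions: H2 (1 atm), Pd/C (10 wt% zerovalent palladium on carbon), EtOAc/MeOH, 23 °C
Reagents that add atoms: none
Why: Catalytic hydrogenolysis should cleave all seven acyclic benzylic C–O bonds (the 4-(benzyloxy)benzyl ethers falling apart to 4-methylphenol and toluene), while the diarylmethane C–C bonds, the chelated C4 ketone, the cyclic C2–O1 bond and both stereocentres are expected to survive these neutral conditions.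

**Compound list**

1 | 2,4,6-trihydroxyacetophenone (phloroacetophenone) | CC(=O)c1c(O)cc(O)cc1O | starting material
2 | 4-(benzyloxy)benzyl alcohol | OCc1ccc(OCc2ccccc2)cc1 | starting material
3 | 1-{3,5-bis[4-(benzyloxy)benzyl]-2,4,6-trihydroxyphenyl}ethan-1-one | CC(=O)c1c(O)c(Cc2ccc(OCc3ccccc3)cc2)c(O)c(Cc2ccc(OCc3ccccc3)cc2)c1O | intermediate
4 | 1-{3,5-bis[4-(benzyloxy)benzyl]-2,4-bis{[4-(benzyloxy)benzyl]oxy}-6-hydroxyphenyl}ethan-1-one | CC(=O)c1c(O)c(Cc2ccc(OCc3ccccc3)cc2)c(OCc2ccc(OCc3ccccc3)cc2)c(Cc2ccc(OCc3ccccc3)cc2)c1OCc1ccc(OCc2ccccc2)cc1 | intermediate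
5 | 4-(benzyloxy)benzyl chloride | ClCc1ccc(OCc2ccccc2)cc1 | starting material
6 | 1-{3,5-bis[4-(benzyloxy)benzyl]-2,4,6-tris{[4-(benzyloxy)benzyl]oxy}phenyl}ethan-1-one | CC(=O)c1c(OCc2ccc(OCc3ccccc3)cc2)c(Cc2ccc(OCc3ccccc3)cc2)c(OCc2ccc(OCc3ccccc3)cc2)c(Cc2ccc(OCc3ccccc3)cc2)c1OCc1ccc(OCc2ccccc2)cc1 | intermediate
7 | 1-{3,5-bis[4-(benzyloxy)benzyl]-2,4,6-tris{[4-(benzyloxy)benzyl]oxy}phenyl}-4,4,4-trifluorobutane-1,3-dione | FC(F)(F)C(=O)CC(=O)c1c(OCc2ccc(OCc3ccccc3)cc2)c(Cc2ccc(OCc3ccccc3)cc2)c(OCc2ccc(OCc3ccccc3)cc2)c(Cc2ccc(OCc3ccccc3)cc2)c1OCc1ccc(OCc2ccccc2)cc1 | intermediate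
8 | 2-diazo-1-{3,5-bis[4-(benzyloxy)benzyl]-2,4,6-tris{[4-(benzyloxy)benzyl]oxy}phenyl}ethan-1-one | [N-]=[N+]=CC(=O)c1c(OCc2ccc(OCc3ccccc3)cc2)c(Cc2ccc(OCc3ccccc3)cc2)c(OCc2ccc(OCc3ccccc3)cc2)c(Cc2ccc(OCc3ccccc3)cc2)c1OCc1ccc(OCc2ccccc2)cc1 | intermediate
9 | 2-{3,5-bis[4-(benzyloxy)benzyl]-2,4,6-tris{[4-(benzyloxy)benzyl]oxy}phenyl}-2-oxoacetaldehyde | O=CC(=O)c1c(OCc2ccc(OCc3ccccc3)cc2)c(Cc2ccc(OCc3ccccc3)cc2)c(OCc2ccc(OCc3ccccc3)cc2)c(Cc2ccc(OCc3ccccc3)cc2)c1OCc1ccc(OCc2ccccc2)cc1 | intermediate
10 | 1,6-biradical from 9 (hydroxy-substituted radical at the later C3, aryloxy benzylic radical at the later C2) | O[CH]C(=O)c1c(O[CH]c2ccc(OCc3ccccc3)cc2)c(Cc2ccc(OCc3ccccc3)cc2)c(OCc2ccc(OCc3ccccc3)cc2)c(Cc2ccc(OCc3ccccc3)cc2)c1OCc1ccc(OCc2ccccc2)cc1 | intermediate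
11 | (2R,3R)-2-[4-(benzyloxy)phenyl]-6,8-bis[4-(benzyloxy)benzyl]-5,7-bis{[4-(benzyloxy)benzyl]oxy}-3-hydroxychroman-4-one | O=C1c2c(OCc3ccc(OCc4ccccc4)cc3)c(Cc3ccc(OCc4ccccc4)cc3)c(OCc3ccc(OCc4ccccc4)cc3)c(Cc3ccc(OCc4ccccc4)cc3)c2O[C@H](c2ccc(OCc3ccccc3)cc2)[C@H]1O | intermediate
12 | gericudranin D, (2R,3R)-3,5,7-trihydroxy-6,8-bis(4-hydroxybenzyl)-2-(4-hydroxyphenyl)chroman-4-one | O=C1c2c(O)c(Cc3ccc(O)cc3)c(O)c(Cc3ccc(O)cc3)c2O[C@H](c2ccc(O)cc2)[C@H]1O | target

**Step count and risks**

Total step count: 8. Longest linear sequence: 8 steps (1 to 12); 2 and 5 are purchased.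

Steps most likely to fail:

1. Step 7 (proposed new method). The triplet may abstract through the ketone oxygen instead, leading to five-membered closure. Unbound substrate may cyclize in the background, so that face discrimination at C3 is weak. Photodecarbonylation of the glyoxal may compete. The fallback uses known chemistry, sets out from diazoketone 8 and comes back at 11. Decomposition of 8 with the chiral divalent rhodium carboxylate Rh2(PTTL)4 (dirhodium tetrakis[N-phthaloyl-tert-leucinate], 1 mol%, toluene, −20 °C; the catalyst enantiomer is chosen for the (2S)-flavanone) should insert the carbene into a C–H bond of the same ortho O–CH2 group. This is the intramolecular C–H insertion alpha to an ether oxygen known to turn o-alkoxyaryl diazoketones into chroman-4-ones; it forms the same C2–C3 bond under catalyst control at C2, though an oxonium ylide with 1,2-benzyl shift is a known side path. It would give the flavanone (2S)-2-[4-(benzyloxy)phenyl]-6,8-bis[4-(benzyloxy)benzyl]-5,7-bis{[4-(benzyloxy)benzyl]oxy}chroman-4-one F1. TMSOTf and Et3N (CH2Cl2, 0 °C) would convert it into the trimethylsilyl enol ether F2. Dimethyldioxirane (acetone, −40 °C) would epoxidize the enol ether anti to the C2 aryl group (Rubottom oxidation) to the silyloxy epoxide F3. Work-up with aqueous citric acid would open F3 to 11 with loss of trimethylsilanol.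

2. Step 1. The benzylic cation precursor may self-condense to oligomers, and the reaction may stall after the first benzylation. The fallback sets out from 1 and comes back at 3: C-benzylation through the phloroglucinolate, with chloride 5 (2.1 equiv) in aqueous KOH at 0 °C, the classical C-alkylation of acylphloroglucinol anions in protic media. It makes no compound outside the list (F0).

3. Step 2. The activated p-alkoxybenzyl alcohol may ionize and be lost to side reactions, and etherification may stop early or run on, giving mixtures of mono-, di- and tri-ethers (the tri-ether is 6 and is harmless). The fallback sets out from 3 and comes back at 4: Williamson etherification with chloride 5 (2.1 equiv), K2CO3, acetone, reflux. It activates the phenols as phenoxides instead of the alcohol; they should react in the order of their acidity under these mild conditions, and the last chelated hydroxyl is left for step 3. It makes no compound outside the list (F0).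

**Further compounds**

F1 | step 7 | (2S)-2-[4-(benzyloxy)phenyl]-6,8-bis[4-(benzyloxy)benzyl]-5,7-bis{[4-(benzyloxy)benzyl]oxy}chroman-4-one | O=C1c2c(OCc3ccc(OCc4ccccc4)cc3)c(Cc3ccc(OCc4ccccc4)cc3)c(OCc3ccc(OCc4ccccc4)cc3)c(Cc3ccc(OCc4ccccc4)cc3)c2O[C@H](c2ccc(OCc3ccccc3)cc2)C1
F2 | step 7 | (2S)-2-[4-(benzyloxy)phenyl]-6,8-bis[4-(benzyloxy)benzyl]-5,7-bis{[4-(benzyloxy)benzyl]oxy}-4-[(trimethylsilyl)oxy]-2H-chromene | C[Si](C)(C)OC1=C[C@@H](c2ccc(OCc3ccccc3)cc2)Oc2c(Cc3ccc(OCc4ccccc4)cc3)c(OCc3ccc(OCc4ccccc4)cc3)c(Cc3ccc(OCc4ccccc4)cc3)c(OCc3ccc(OCc4ccccc4)cc3)c12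
F3 | step 7 | 3,4-epoxide of F2 (4-trimethylsilyloxy, oxirane oxygen anti to the C2 aryl group) | C[Si](C)(C)O[C@@]12O[C@@H]1[C@@H](c1ccc(OCc3ccccc3)cc1)Oc1c(Cc3ccc(OCc4ccccc4)cc3)c(OCc3ccc(OCc4ccccc4)cc3)c(Cc3ccc(OCc4ccccc4)cc3)c(OCc3ccc(OCc4ccccc4)cc3)c12
F0 | step 1 | none | none
F0 | step 2 | none | none
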